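All runs come from a simulation with constants of no real substance; scatter was added.

- I start from one constant, kQ, the rate constant of the step L + D → Q. I suppose this is the way Q forms: one Q counts as two D.

| flask | D | E | J | remark | time |
|---|---|---|---|---|---|
| winter | 0.31 M | 0.31 M | 0.62 mM | run made earlier |  |
| autumn | 0.31 M | 0.31 M | 0.42 mM | run made earlier |  |
| midnight | 0.31 M | 0.31 M | 0.93 mM | run made earlier |  |
| south-west | 0.31 M | 0.310 M | 0.62 mM | a single well-mixed tank run continuously and read at steady state, 25 min in it on average |  |
| north-east | 0.31 M (fed, over 12.5 min) | 0.310 M | 0.62 mM | all but D at the start; D goes in evenly over 12.5 min, the run ends at 25 min | 25 min |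
| south-east | 0.31 M | 0.310 M (fed, over 12.5 min) | 0.62 mM | all but E at the start; E goes in evenly over 12.5 min, the run ends at 25 min | 25 min |
| south | 0.31 M | 0.310 M | 0.62 mM | everything together in a closed stirred flask, run for 25 min | 25 min |

| run | time / min | L / % | Q / % |
|---|---|---|---|
| winter | 3.00 | 21 | 54 |
| winter | 6.00 | 25 | 73 |
| winter | 10.0 | 25 | 78 |
| winter | 12.0 | 26 | 79 |
| winter | 15.0 | 25 | 78 |
| autumn | 1.33 | 10 | 18 |
| autumn | 2.50 | 13 | 41 |
| autumn | 4.00 | 16 | 61 |
| autumn | 8.00 | 18 | 78 |
| autumn | 15.0 | 18 | 81 |
| midnight | 3.00 | 29 | 58 |
| midnight | 6.00 | 34 | 69 |
| midnight | 10.0 | 32 | 71 |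
| midnight | 12.0 | 31 | 68 |
| midnight | 15.0 | 33 | 68 |

(readings scatter by 1.5 percentage points)

- percentages count the D that a species holds: one Q counts as two
- the stated concentrations are those of everything mixed, before any reaction; amounts are the same in each set-up
- the earlier runs were read with a standard deviation of 1.5 percentage points
- the feed brings no volume worth counting
- the earlier runs were made in a closed, stirred flask

* the set-up with the highest share of L in all that became L or Q, at the outlet or at the end ("none" if the first two lie within 2 percentage points) (south-west / north-east / south-east / south / none)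
* share of L in all that became L or Q, at the outlet or at the end, south-west
* share of L in all that became L or Q, at the outlet or at the end, north-east
* share of L in all that became L or Q, at the outlet or at the end, south-east
* share of L in all that became L or Q, at the outlet or at the end, south

- In the autumn run, from 2.50 min to 4.00 min, Q rises by 20 percentage points while D stands near 34.5 % and L near 14.5 %. One Q holds two D, so I read kQ = 4.30 L mol⁻¹ min⁻¹, with the scatter of those readings.
- My first way to the south-east share copies the closed winter run, whose last reading gives a share of 24.3 % L. This supposes that L forms whatever E is present.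
- My second way counts E. I take one E per L made, and south-east starts without E, so I let L form at the dose rate F = 0.0248 M min⁻¹.
- I solve the two ends of south-east in this reckoning. At high D, L sits at its quasi-steady level F/(kQ·D), made as fast as it is eaten; at zero D, L stays.
- To join the ends, roughly: at balance D falls at 0.0496 M min⁻¹, so the balance level climbs as fast as F can fill it at Dc = 0.107 M. L stops following there, at the freeze level Lf = F/(kQ·Dc) = 0.0537 M, which is 17.3 % of the D charged.
- The two ways part, and the first one cheats: the readings of winter show L made at 0.0496 M min⁻¹ on average up to 3.00 min, twice the dose rate and so faster than F can supply. For south-east I commit to 17.3 %.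
- The forecast gives 20 % for south-west, 25 % for north-east, 24 % for south-east and 25 % for south, best none, holding that “E shows no clear rate effect”.

- The flask gives 20.5 % for south-west, 27.8 % for north-east, 16.7 % for south-east and 24.1 % for south, so north-east stands highest. In south-east E peaks at 0.138 M, less than the 0.310 M that the closed south flask starts with. Lf, as a share of the D charged, lies 0.60 points from the south-east result, but that closeness is no check: at 12.5 min 44.4 % of the E charged still stands in south-east, so E went out on average slower than F, against my supposition.

    D + J ⇌ G (K = 1.10 L mol⁻¹, k = 170 L mol⁻¹ s⁻¹)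
    E + G → Z (k = 74.0 L mol⁻¹ s⁻¹)
    Z → X (k = 8.10 s⁻¹)
    X → J + L (k = 6.90 s⁻¹)
    D + L → Q (k = 0.0660 L mol⁻¹ s⁻¹)
- The neighbour doses 0.53 M of E over the same 12.5 min, so F becomes 0.0424 M min⁻¹ and Lf becomes 0.0702 M, a share of 22.7 %. The computed flask gives 21.9 %.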